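**Plan**
The retrosynthesis first removes three benzyl ethers, then cuts the depside link once, between the ester oxygen and C4 of ring B, leaving the acyl–oxygen bond intact.
This gives a ring A benzoic acid and a ring B aryl(2,4,6-trimethoxyphenyl)iodonium salt. C4 of ring B sits between the C3 and C5 methyl groups and para to the C1 ester, so it has no ortho hydrogen and is the crowded, electron-poor aryl that trivalent iodine gives up.
Forward, ring A: methyl 2,4-dihydroxy-3,6-dimethylbenzoate is chlorinated at its only ring C–H, benzylated and saponified.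
Forward, ring B: 2,4,5-trimethylphenol is carboxylated at its only free ortho carbon, esterified, iodinated at the last ring C–H, benzylated and converted into the iodonium tosylate.
The two halves are joined by carboxylate O-arylation and the benzyl groups are then removed; both benzene rings are bought and no ring is formed.
The target has no stereocentre, so no stereochemistry has to be set.

Key step: step 9

Remark: phenoxide, carboxylate and boron aryloxide forms that only carry a numbered compound into or out of a work-up are treated as that compound and are not numbered; the iodonium carboxylate of step 9 is a distinct species and is numbered.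

**Step 1**
Reactants: 1 methyl 2,4-dihydroxy-3,6-dimethylbenzoate
Product: 2 methyl 5-chloro-2,4-dihydroxy-3,6-dimethylbenzoate
Conditions: SO2Cl2 (1.05 equiv), Et2O, 0 °C to rt
Reagents that add atoms: sulfuryl chloride, O=S(=O)(Cl)Cl
Why: Electrophilic aromatic chlorination can only take place at C5, the single ring C–H, which is ortho to the C4 hydroxyl and para to the C2 hydroxyl, and one equivalent of reagent at low temperature should stop at the monochloride.

**Step 2**
Reactants: 2 methyl 5-chloro-2,4-dihydroxy-3,6-dimethylbenzoate
Product: 3 methyl 2,4-bis(benzyloxy)-5-chloro-3,6-dimethylbenzoate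
Conditions: BnBr (excess), K2CO3, DMF, 60 °C
Reagents that add atoms: benzyl bromide, BrCc1ccccc1
Why: Williamson ether synthesis on both phenoxides, where warming in DMF with excess benzyl bromide should overcome the hydrogen bond of the C2 hydroxyl and the crowding around the C4 hydroxyl.

**Step 3**
Reactants: 3 methyl 2,4-bis(benzyloxy)-5-chloro-3,6-dimethylbenzoate
Product: 4 2,4-bis(benzyloxy)-5-chloro-3,6-dimethylbenzoic acid (the same compound as 4,6-bis(benzyloxy)-3-chloro-2,5-dimethylbenzoic acid)
Conditions: KOH, DMSO/H2O, 100 °C; then aq. HCl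
Reagents that add atoms: potassium hydroxide, [K+].[OH-]
Why: Saponification of a doubly ortho-substituted methyl benzoate needs weakly solvated hydroxide, which hot aqueous DMSO supplies, while the benzyl ethers and the unactivated aryl chloride are inert to it.

**Step 4**
Reactants: 5 2,4,5-trimethylphenol
Product: 6 2-hydroxy-3,5,6-trimethylbenzoic acid
Conditions: NaOH, H2O, then dried; CO2 (50 bar), 160 °C; then aq. HCl
Reagents that add atoms: carbon dioxide, O=C=O
Why: Kolbe–Schmitt carboxylation of the sodium phenoxide delivers CO2 to the ortho position through the sodium chelate, and C6 is the only free ortho carbon (the para carbon carries a methyl group), the same situation as in the carboxylation of thymol to o-thymotic acid.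

**Step 5**
Reactants: 6 2-hydroxy-3,5,6-trimethylbenzoic acid
Product: 7 methyl 2-hydroxy-3,5,6-trimethylbenzoate
Conditions: MeI, KHCO3, DMF, rt
Reagents that add atoms: iodomethane, CI
Why: SN2 O-alkylation of the carboxylate avoids the slow Fischer esterification of a doubly ortho-substituted acid, and hydrogen carbonate is too weak a base to ionise the hydrogen-bonded phenol.

**Step 6**
Reactants: 7 methyl 2-hydroxy-3,5,6-trimethylbenzoate
Product: 8 methyl 2-hydroxy-4-iodo-3,5,6-trimethylbenzoate
Conditions: NIS (1.1 equiv), TFA, 0 °C to rt, dark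
Reagents that add atoms: N-iodosuccinimide, O=C1CCC(=O)N1I
Why: Electrophilic aromatic iodination can end only at C4, the one ring C–H, which lies between two methyl groups; attack at the substituted carbons is reversible, and acid-activated NIS should be electrophilic enough for a position para to an ester.

**Step 7**
Reactants: 8 methyl 2-hydroxy-4-iodo-3,5,6-trimethylbenzoate
Product: 9 methyl 2-(benzyloxy)-4-iodo-3,5,6-trimethylbenzoate
Conditions: BnBr, K2CO3, DMF, 60 °C
Reagents that add atoms: benzyl bromide, BrCc1ccccc1
Why: Williamson ether synthesis, which keeps the phenol from being oxidised in step 8 and from competing as a nucleophile in step 9.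

**Step 8**
Reactants: 9 methyl 2-(benzyloxy)-4-iodo-3,5,6-trimethylbenzoate; 10 1,3,5-trimethoxybenzene
Product: 12 [3-(benzyloxy)-4-(methoxycarbonyl)-2,5,6-trimethylphenyl](2,4,6-trimethoxyphenyl)iodonium tosylate, via hydroxy(tosyloxy)iodoarene 11 (not isolated)
Conditions: mCPBA, TsOH·H2O, MeCN, 77 °C; then 10, 77 °C; Et2O trituration
Reagents that add atoms: p-toluenesulfonic acid monohydrate, Cc1ccc(S(=O)(=O)O)cc1.O; mCPBA, O=C(OO)c1cccc(Cl)c1 (its oxygen is held only in 11 and leaves as water)
Why: One-pot oxidation of the aryl iodide to the [hydroxy(tosyloxy)iodo]arene, then electrophilic aromatic substitution of the very electron-rich 1,3,5-trimethoxybenzene at trivalent iodine, is a standard entry to aryl(2,4,6-trimethoxyphenyl)iodonium tosylates and tolerates two ortho methyl groups.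

**Step 9**
Reactants: 4 2,4-bis(benzyloxy)-5-chloro-3,6-dimethylbenzoic acid; 12 [3-(benzyloxy)-4-(methoxycarbonyl)-2,5,6-trimethylphenyl](2,4,6-trimethoxyphenyl)iodonium tosylate
Product: 14 methyl 2-(benzyloxy)-4-{[2,4-bis(benzyloxy)-5-chloro-3,6-dimethylbenzoyl]oxy}-3,5,6-trimethylbenzoate, via iodonium carboxylate 13 (not isolated)
Conditions: 4, KOtBu (1.0 equiv), toluene, rt; then 12, 110 °C
Reagents that add atoms: none
Why: The potassium carboxylate of 4 displaces tosylate from the iodonium centre to give the T-shaped trivalent-iodine carboxylate 13, which on heating undergoes ligand coupling between the carboxylate oxygen and the ipso carbon C4 of ring B while iodine leaves in the monovalent state as 2-iodo-1,3,5-trimethoxybenzene. The closest known reaction type is the metal-free O-arylation of carboxylic acids with diaryliodonium salts, including salts that carry a 2,4,6-trimethoxyphenyl dummy group. No ring is closed and no stereocentre is formed. The step needs the ring B aryl, not the trimethoxyphenyl group, to migrate: ring B is the more electron-poor aryl (ester para to iodine) and has two ortho methyl groups, whereas the trimethoxyphenyl ring is strongly electron-rich and should stay on iodine. Neither aryl has a hydrogen ortho to iodine, so no aryne can form, and with all three phenols benzylated the carboxylate is the only nucleophile. Because the new bond is made at the aryl carbon, the crowded acyl carbon of ring A never has to pass through a tetrahedral intermediate.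

**Step 10**
Reactants: 14 methyl 2-(benzyloxy)-4-{[2,4-bis(benzyloxy)-5-chloro-3,6-dimethylbenzoyl]oxy}-3,5,6-trimethylbenzoate
Product: 15 methyl 4-[(5-chloro-2,4-dihydroxy-3,6-dimethylbenzoyl)oxy]-2-hydroxy-3,5,6-trimethylbenzoate
Conditions: BCl3, pentamethylbenzene, CH2Cl2, −78 to 0 °C; then H2O
Reagents that add atoms: none
Why: Lewis-acid debenzylation in which pentamethylbenzene traps the benzyl cations by Friedel–Crafts alkylation should cleave the three aryl benzyl ethers at low temperature without reducing the aryl chloride and without attacking the methyl ester or the depside ester.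

**Compound list**
1 | methyl 2,4-dihydroxy-3,6-dimethylbenzoate | COC(=O)c1c(C)cc(O)c(C)c1O | starting material
2 | methyl 5-chloro-2,4-dihydroxy-3,6-dimethylbenzoate | COC(=O)c1c(C)c(Cl)c(O)c(C)c1O | intermediate
3 | methyl 2,4-bis(benzyloxy)-5-chloro-3,6-dimethylbenzoate | COC(=O)c1c(C)c(Cl)c(OCc2ccccc2)c(C)c1OCc1ccccc1 | intermediate
4 | 2,4-bis(benzyloxy)-5-chloro-3,6-dimethylbenzoic acid | O=C(O)c1c(C)c(Cl)c(OCc2ccccc2)c(C)c1OCc1ccccc1 | intermediate
5 | 2,4,5-trimethylphenol | Oc1cc(C)c(C)cc1C | starting material
6 | 2-hydroxy-3,5,6-trimethylbenzoic acid | OC(=O)c1c(C)c(C)cc(C)c1O | intermediate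
7 | methyl 2-hydroxy-3,5,6-trimethylbenzoate | COC(=O)c1c(C)c(C)cc(C)c1O | intermediate
8 | methyl 2-hydroxy-4-iodo-3,5,6-trimethylbenzoate | COC(=O)c1c(C)c(C)c(I)c(C)c1O | intermediate
9 | methyl 2-(benzyloxy)-4-iodo-3,5,6-trimethylbenzoate | COC(=O)c1c(C)c(C)c(I)c(C)c1OCc1ccccc1 | intermediate
10 | 1,3,5-trimethoxybenzene | COc1cc(OC)cc(OC)c1 | starting material
11 | methyl 2-(benzyloxy)-4-[hydroxy(tosyloxy)iodo]-3,5,6-trimethylbenzoate | COC(=O)c1c(C)c(C)c(I(O)OS(=O)(=O)c2ccc(C)cc2)c(C)c1OCc1ccccc1 | intermediate
12 | [3-(benzyloxy)-4-(methoxycarbonyl)-2,5,6-trimethylphenyl](2,4,6-trimethoxyphenyl)iodonium tosylate | COC(=O)c1c(C)c(C)c([I+]c2c(OC)cc(OC)cc2OC)c(C)c1OCc1ccccc1.Cc1ccc(S(=O)(=O)[O-])cc1 | intermediate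
13 | [3-(benzyloxy)-4-(methoxycarbonyl)-2,5,6-trimethylphenyl](2,4,6-trimethoxyphenyl)iodonium 2,4-bis(benzyloxy)-5-chloro-3,6-dimethylbenzoate | COC(=O)c1c(C)c(C)c([I+]c2c(OC)cc(OC)cc2OC)c(C)c1OCc1ccccc1.[O-]C(=O)c1c(C)c(Cl)c(OCc2ccccc2)c(C)c1OCc1ccccc1 | intermediate
14 | methyl 2-(benzyloxy)-4-{[2,4-bis(benzyloxy)-5-chloro-3,6-dimethylbenzoyl]oxy}-3,5,6-trimethylbenzoate | COC(=O)c1c(C)c(C)c(OC(=O)c2c(C)c(Cl)c(OCc3ccccc3)c(C)c2OCc2ccccc2)c(C)c1OCc1ccccc1 | intermediate
15 | methyl 4-[(5-chloro-2,4-dihydroxy-3,6-dimethylbenzoyl)oxy]-2-hydroxy-3,5,6-trimethylbenzoate | COC(=O)c1c(C)c(C)c(OC(=O)c2c(C)c(Cl)c(O)c(C)c2O)c(C)c1O | target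

**Count**
Total steps: 10. Longest linear sequence: 7 steps (5 to 15, steps 4 to 10).

**Steps most likely to fail**

Step 9. Ligand coupling between a doubly ortho-substituted carboxylate and a doubly ortho-substituted aryl may be slower than thermal decomposition of the iodonium salt or transfer of the wrong aryl group. The fallback makes the acyl–oxygen bond instead and sets out from 9. Iodine–magnesium exchange (iPrMgCl·LiCl, THF, −30 °C), trapping with B(OMe)3 and aqueous work-up should give [3-(benzyloxy)-4-(methoxycarbonyl)-2,5,6-trimethylphenyl]boronic acid F1. Oxidation with aqueous H2O2 in THF/NaHCO3 should then give methyl 2-(benzyloxy)-4-hydroxy-3,5,6-trimethylbenzoate F2. Acylation of F2 with acid 4 through its mixed trifluoroacetic anhydride ((CF3CO)2O, toluene, rt), a classical depside esterification that proceeds through an acylium-like species, comes back to the route at 14.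

Step 6. Substitution at a carbon para to the ester may be slow enough that oxidation of the free phenol or stalling at reversible ipso adducts takes over. The fallback sets out from 7 and uses the more reactive halogen. Br2 in AcOH should give methyl 4-bromo-2-hydroxy-3,5,6-trimethylbenzoate F3, relying on the known shift of bromine from a bromodienone to the meta carbon of fully ortho/para-substituted phenols. Benzylation (BnBr, K2CO3, DMF) gives methyl 2-(benzyloxy)-4-bromo-3,5,6-trimethylbenzoate F4. A copper-catalysed aromatic Finkelstein exchange (CuI, NaI, trans-N,N'-dimethylcyclohexane-1,2-diamine, dioxane, 110 °C) comes back to the route at 9.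

Step 8. The benzyl ether may be lost, or the electron-rich ring oxidised, under hot peracid and sulfonic acid. The fallback sets out from 9 and is stepwise and free of strong acid. NaBO3·4H2O in AcOH at 45 °C should give methyl 2-(benzyloxy)-4-(diacetoxyiodo)-3,5,6-trimethylbenzoate F5. Condensation with 10 in 2,2,2-trifluoroethanol at rt should give [3-(benzyloxy)-4-(methoxycarbonyl)-2,5,6-trimethylphenyl](2,4,6-trimethoxyphenyl)iodonium acetate F6. Exchange of acetate for the carboxylate of acid 4 in toluene, with removal of acetic acid, comes back to the route at 13, which is heated as in step 9 to give 14.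

**Further compounds**
F1 | step 9 | [3-(benzyloxy)-4-(methoxycarbonyl)-2,5,6-trimethylphenyl]boronic acid | COC(=O)c1c(C)c(C)c(B(O)O)c(C)c1OCc1ccccc1
F2 | step 9 | methyl 2-(benzyloxy)-4-hydroxy-3,5,6-trimethylbenzoate | COC(=O)c1c(C)c(C)c(O)c(C)c1OCc1ccccc1
F3 | step 6 | methyl 4-bromo-2-hydroxy-3,5,6-trimethylbenzoate | COC(=O)c1c(C)c(C)c(Br)c(C)c1O
F4 | step 6 | methyl 2-(benzyloxy)-4-bromo-3,5,6-trimethylbenzoate | COC(=O)c1c(C)c(C)c(Br)c(C)c1OCc1ccccc1
F5 | step 8 | methyl 2-(benzyloxy)-4-(diacetoxyiodo)-3,5,6-trimethylbenzoate | COC(=O)c1c(C)c(C)c(I(OC(C)=O)OC(C)=O)c(C)c1OCc1ccccc1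
F6 | step 8 | [3-(benzyloxy)-4-(methoxycarbonyl)-2,5,6-trimethylphenyl](2,4,6-trimethoxyphenyl)iodonium acetate | COC(=O)c1c(C)c(C)c([I+]c2c(OC)cc(OC)cc2OC)c(C)c1OCc1ccccc1.CC(=O)[O-]
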